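| flask | free monomer | initiator | impurity | remark | time |
|---|---|---|---|---|---|
| south-east | 2 M | 4 mM | 0.55 mM | run made earlier |  |
| south | 2 M | 4 mM | 0.83 mM | run made earlier |  |
| north-east | 2 M | 6 mM | 1.1 mM | run made earlier |  |
| flask | 2.0 M | 4.0 mM | 1.1 mM |  | 12 min |

| run | time / min | monomer in chains / % | free monomer / % |
|---|---|---|---|
| south-east | 1.00 | 11.9 | 78.5 |
| south-east | 2.00 | 24.0 | 57.1 |
| south-east | 3.00 | 32.2 | 42.2 |
| south-east | 6.00 | 41.3 | 23.2 |
| south-east | 12.0 | 36.4 | 15.3 |
| south | 1.00 | 11.0 | 78.2 |
| south | 2.00 | 22.4 | 58.7 |
| south | 3.00 | 31.1 | 44.6 |
| south | 6.00 | 40.1 | 22.7 |
| south | 12.0 | 35.4 | 15.9 |
| north-east | 1.00 | 15.9 | 73.9 |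
| north-east | 3.00 | 39.9 | 36.3 |
| north-east | 6.00 | 47.4 | 19.7 |
| north-east | 8.00 | 45.9 | 17.0 |
| north-east | 12.0 | 38.3 | 17.0 |

(readings scatter by 0.5 percentage points)

- the average divides the monomer in chains by the number of chains begun, living and dead together
- reactions considered so far: free monomer + initiator -> living end + monomer in chains; free monomer + living end -> monomer in chains + living end; monomer in chains + living end -> free monomer + living end; free monomer -> uncatalysed product; initiator + impurity -> spent initiator
- the earlier runs do not show the number of chains; that part of a forecast is a guess

- whether the average number of monomer units in a chain (chains begun, living or dead) reaches 200 by 12 min (no / yes)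
- average number of monomer units in a chain (chains begun, living or dead) at 12 min

The ratio of impurity to initiator charged in the flask is 0.275, and it tells whether the bench rule of one chain per initiator may be used. The rule needs the monomer in chains at 12 min. The two runs with 4 mM of initiator read 36.4% and 35.4% there, and a straight line through them in impurity gives 34.4% for the flask. Divided by the initiator charge, this makes an average of 172, less than the 200 wanted.

But in this flask the rule stops working once impurity removes too large a share of the initiator for the average to stay below 200. A share of 0.139 already brings this average up to the wanted length, and the flask's ratio is larger. The balance of initiator therefore replaces the rule. Impurity is the limiting reagent of its step with initiator, and if it takes initiator one for one and what it leaves begins chains, the chains begun number 2.90 mM, the initiator charge less the impurity charge. The south-east and south readings of monomer in chains at 1.00 min stand in the ratio 1.08, and the same balance for those runs gives 1.09; with a scatter of 0.5 percentage points on each reading, this leans towards the balance without proving it. On that balance, the reckoning here gives 237 for the flask.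

The forecast says yes, with an average of 235, on the ground that “impurity seems to destroy initiator one-for-one”.

The flask gives yes, with an average of 235, and it passes 200 at 2.97 min.

free monomer + initiator → living end + monomer in chains (k = 1.08 /M/min); free monomer + living end → monomer in chains + living end, rate k2*[living end]*[free monomer] (k = 86.6 /M/min); monomer in chains + living end → free monomer + living end, rate k3*[living end] as long as [monomer in chains] is above zero (k = 36.4 /min); free monomer → uncatalysed product (k = 0.120 /min); initiator + impurity → spent initiator (k = 11000 /M/min) Monomer in chains is made 1.92 times as fast as it is used up at 3.50 min, but 0.730 times as fast at 12.0 min, when the flask holds 34.1% in chains and 50.6% as uncatalysed product. In the north-east run the same balance gives 4.90 mM of chains, so the wanted length needs 49.0% of the charge in chains, and its highest reading is 47.4%.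

All runs are simulated on assumed constants; scatter was added.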